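Time is the axis to watch in this reaction: between 15.0 min and 20.0 min the alpha run gains 3 percentage points of target.

| flask | substrate | coupling partner | free catalyst | impurity | remark |
|---|---|---|---|---|---|
| alpha | 8 mM | 24 mM | 60 µM | 11 µM | run made earlier |
| zeta | 18 mM | 24 mM | 60 µM | 11 µM | run made earlier |
| flask | 12 mM | 24.0 mM | 60 µM | 11 µM |  |

| run | time / min | target / % |
|---|---|---|
| alpha | 2.00 | 8.0 |
| alpha | 5.00 | 17.4 |
| alpha | 10.0 | 28.0 |
| alpha | 15.0 | 31.5 |
| alpha | 20.0 | 34.5 |
| zeta | 1.50 | 5.3 |
| zeta | 3.00 | 6.3 |
| zeta | 6.00 | 11.0 |
| zeta | 10.0 | 13.5 |
| zeta | 20.0 | 17.6 |

(readings scatter by 1 percentage point)

- the analysis behind the earlier runs scatters by 1 percentage point, standard deviation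
- what may be going on: catalyst intermediate A -> by-product + catalyst intermediate B; catalyst intermediate B -> catalyst intermediate C; free catalyst + impurity -> spent catalyst; catalyst intermediate E -> free catalyst + target; coupling partner -> decomposed reagent; substrate + catalyst intermediate C <-> catalyst intermediate D; coupling partner + free catalyst <-> catalyst intermediate A; catalyst intermediate D -> catalyst intermediate E
- no earlier run changes the charge of free catalyst; that part of a forecast is a guess
- no earlier run changes the charge of coupling partner; that part of a forecast is a guess

* factor on the rate of making target when 10% of the substrate are converted if coupling partner is charged twice over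
* factor on the rate when 10% of the substrate are converted if free catalyst is charged at 300 µM instead

In concentration, the alpha run holds 2.76 mM of target at 20.0 min and the zeta run 3.17 mM. The substrate charges differ by a factor of 2.25, but these amounts differ by a factor of 1.15. Both runs were charged the same coupling partner and the same free catalyst, so the readings do not show target following either charge. A bench rule for these two charges follows: target at this time is taken as one amount across substrate charges between those of the two runs. Let φ = 0.124, the partner yield: target at 20.0 min per coupling partner charged, averaged over both runs, so that a bending curve is replaced by one mean share. The error of that mean shows on the alpha run, where φ gives 37.1% against 34.5% read, with a scatter of 1 point.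

For the flask, my own reckoning gives 2.96 mM of target, or 24.7% of its substrate. The rule has two borders. The ratio φ·(partner charge)/(substrate charge) must stay below one, and here it is 0.247. Also, φ comes from runs at one partner charge and one catalyst charge, so it gives neither asked factor.

The forecast puts the factor for doubled partner at 2.5 and that for more catalyst at 8.5, on the ground that “this decay must come from coupling partner decomposing”.

The flask gives 1.41 and 7.42, so the first forecast value is high by a factor of 1.77 and the second lies within tolerance.

    catalyst intermediate A → by-product + catalyst intermediate B (k = 1100 /min)
    catalyst intermediate B → catalyst intermediate C (k = 200 /min)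
    free catalyst + impurity → spent catalyst (k = 17000 /M/s)
    catalyst intermediate E → free catalyst + target (k = 1100 /min)
    coupling partner → decomposed reagent (k = 0.160 /min)
    substrate + catalyst intermediate C ⇌ catalyst intermediate D (K = 3800 /M, k = 1900 /M/min)
    coupling partner + free catalyst ⇌ catalyst intermediate A (K = 2100 /M, k = 890 /M/min)
    catalyst intermediate D → catalyst intermediate E (k = 27.0 /min)

At 20.0 min the flask holds 24.9% target, so its φ is 0.125. At 3.61 min, decomposition uses coupling partner 7.5 times as fast as the forward step to catalyst intermediate A taken alone, a share of 0.117 for that step, and 2.20% of the partner remains at 20.0 min. On the zeta run, the mean φ gives 16.5% against 17.6% read at 20.0 min.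

(The data stem from a simulated flask for substances that don't exist, and the scatter is random.)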